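**Retrosynthetic overview**

1. Labdane numbering is used. Ring A is C1–C5 plus C10 and ring B is C5–C10. C17 sits on C8, C18 (CH2OH) and C19 (CH3) on C4, C20 on C10, and the side chain C11–C16 on C9.
2. Enabling feature: in ring A the quaternary C4 lies between the O-bearing C3 and the O-bearing C18 (triad O–C3–C4–C18–O). This 1,3-diol is the retron of a reductive union of two electrophilic carbons, the oxirane carbon C4 (oxirane C4/C18) and the aldehyde carbon C3. The key disconnection is therefore C3–C4.
3. The monocyclic epoxy dialdehyde comes from a ring B triene. One double hydroformylation adds C3 to a C10 vinyl group and C14 to a C9 allyl group. After ring closure C14 is taken to the diene by α-methylenation and Wittig methylenation, and the 3-acetate is set last.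
4. Ring B with C5, C9 and C10 comes from (−)-verbenone. Vinyl and allyl both enter anti to the gem-dimethyl bridge. The cyclobutane (a temporary ring) is then cleaved, so the bridge becomes the C5 isopropenyl group (C4, C18, C19). Methyl addition to the C8 ketone sets C8.
5. Ring order: ring B is present from the start, the cyclobutane is opened in step 3, and ring A is closed last in step 8.

Key step: step 8

Assumption: the oxirane carbon in 9 and 10 (and in F1) and the orthoester carbon in 14 are carried as mixtures of epimers and written without configuration, because both centres are erased in the following step.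

Step 1
Reactants: 1 (1S,5S)-(−)-verbenone
Product: 2 (1S,4R,5R)-4,6,6-trimethyl-4-vinylbicyclo[3.1.1]heptan-2-one (vinyl anti to the gem-dimethyl bridge)
Conditions: CH2=CHMgBr, CuBr·SMe2 (10 mol %), THF, −40 to 0 °C; aq NH4Cl
Reagents that add atoms: vinylmagnesium bromide, C=C[Mg]Br
Why: In this copper-catalysed 1,4-addition of a Grignard reagent the gem-dimethyl bridge shields one face of the enone, so the vinyl group (C1–C2) should enter C10 from the methylene-bridge face and set the quaternary centre with C20 on the side of the bridge that later becomes the C5 substituent.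

Step 2
Reactants: 2 (1S,4R,5R)-4,6,6-trimethyl-4-vinylbicyclo[3.1.1]heptan-2-one
Product: 4 (1S,3R,4R,5R)-3-allyl-4,6,6-trimethyl-4-vinylbicyclo[3.1.1]heptan-2-one (allyl cis to vinyl), via C9 lithium enolate 3 (not isolated)
Conditions: LiN(i-Pr)2, THF, −78 to 0 °C; allyl iodide, DMPU, −78 °C to rt
Reagents that add atoms: allyl iodide, C=CCI
Why: In this enolate alkylation the ketone can enolise only towards C9 because C7 is a bridgehead, and the overhanging methyl of the bridge should again force the electrophile to the methylene-bridge face, which sets C9 with the allyl group (C11–C13) cis to the vinyl group and trans to C20.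

Step 3
Reactants: 4 (1S,3R,4R,5R)-3-allyl-4,6,6-trimethyl-4-vinylbicyclo[3.1.1]heptan-2-one
Product: 5 (4R,5R,6R)-6-allyl-5-methyl-4-(prop-1-en-2-yl)-5-vinylcyclohex-1-en-1-yl acetate
Conditions: BF3·OEt2, Zn(OAc)2, Ac2O, 0 °C to rt
Reagents that add atoms: acetic anhydride, CC(=O)OC(C)=O
Why: In this Lewis acid-promoted cyclobutane cleavage of a nopinone-type ketone the activated carbonyl releases the strained C7–C4 bond to a tertiary cation that loses a methyl proton to give the isopropenyl group, while the enol is trapped as its acetate on the C7 side, so C5, C9 and C10 are not touched.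

Step 4
Reactants: 5 (4R,5R,6R)-6-allyl-5-methyl-4-(prop-1-en-2-yl)-5-vinylcyclohex-1-en-1-yl acetate
Product: 7 (2R,3R,4R)-2-allyl-3-methyl-4-(prop-1-en-2-yl)-3-vinylcyclohexan-1-one, via ring B lithium enolate 6 (not isolated)
Conditions: MeLi (2.1 equiv), Et2O, 0 °C; inverse quench into AcOH/THF, −78 °C
Reagents that add atoms: none
Why: Cleavage of the enol acetate with methyllithium gives the regiodefined C7=C8 enolate, and its kinetic protonation at C7 should release the ketone without exposing the epimerisable C9 centre to equilibrating base.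

Step 5
Reactants: 7 (2R,3R,4R)-2-allyl-3-methyl-4-(prop-1-en-2-yl)-3-vinylcyclohexan-1-one
Product: 8 (1S,2R,3R,4R)-2-allyl-1,3-dimethyl-4-(prop-1-en-2-yl)-3-vinylcyclohexan-1-ol
Conditions: MeLi, CeCl3 (dried), THF, −78 °C; aq NH4Cl
Reagents that add atoms: methyllithium, [Li]C
Why: In this 1,2-addition of a non-basic organocerium reagent, as with 2-alkylcyclohexanones, equatorial attack on the chair that holds the C9 allyl group equatorial and the C10 vinyl group axial should bring the methyl group (C17) in trans to both, which sets C8 with its hydroxyl cis to the allyl group.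

Step 6
Reactants: 8 (1S,2R,3R,4R)-2-allyl-1,3-dimethyl-4-(prop-1-en-2-yl)-3-vinylcyclohexan-1-ol
Product: 9 epoxide of 8 at the isopropenyl group (2-methyloxiran-2-yl on C5; ring centres as in 8)
Conditions: m-CPBA (1.0 equiv), CH2Cl2, −10 °C
Reagents that add atoms: m-CPBA, O=C(OO)c1cccc(Cl)c1
Why: Prilezhaev epoxidation follows alkene nucleophilicity, so the 1,1-disubstituted isopropenyl group should react ahead of the two monosubstituted alkenes, and the unselective formation of the oxirane centre is harmless because step 8 makes it planar.

Step 7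
Reactants: 9 epoxide of 8 at the isopropenyl group
Product: 10 epoxy dialdehyde (C10 carries 3-oxopropyl; C9 carries 4-oxobutyl; C5 carries 2-methyloxiran-2-yl; ring centres as in 8)
Conditions: Rh(acac)(CO)2 (2 mol %), BIPHEPHOS (4 mol %), CO/H2 (1:1, 10 bar), toluene, 70 °C
Reagents that add atoms: carbon monoxide, [C-]#[O+]
Why: Linear-selective rhodium-catalysed hydroformylation with a wide-bite-angle diphosphite should add C3 to the vinyl group and C14 to the allyl group in one operation, the neopentyl position of the vinyl group excluding the branched aldehyde, and no stereocentre is formed.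

Step 8
Reactants: 10 epoxy dialdehyde
Product: 11 (3R,4S,5S,8S,9R,10R)-3,8,18-trihydroxy-15,16-dinorlabdan-14-al
Conditions: Cp2TiCl2 (2.5 equiv), Mn dust, THF, rt, slow mixing at 0.01 M; 1 M HCl
Reagents that add atoms: none
Why: Cp2TiCl (trivalent titanium, made in the flask from Cp2TiCl2 and Mn) binds the oxirane oxygen and cleaves the C4–O bond homolytically, so both epimers of 10 converge on one planar tertiary C4 radical that keeps the C18–O–Ti group; this nucleophilic radical adds to the C3 aldehyde carbon, and a second Cp2TiCl reduces the oxygen-centred radical to a titanium alkoxide, which stops β-scission and unites two carbons that are both electrophilic in the precursor. The closest known reaction type is the titanocene-mediated reductive opening of epoxides followed by intramolecular radical addition to an aldehyde or ketone carbonyl, which gives cycloalkane-1,3-diols. Ring A is closed in the 6-exo-trig mode onto the C=O bond through a chair transition state that is reachable only from the ring B chair with the C5 and C10 arms both equatorial, so the trans ring fusion follows from the existing C5 and C10 centres. C4 is controlled by the axial C20 methyl group, because the bulky CH2O–TiCp2Cl arm avoids the 1,3-diaxial contact, becomes the equatorial C18 and leaves C19 axial. C3 is controlled by the same chair, in which the titanium-bound carbonyl oxygen should take the pseudo-equatorial site and end as the equatorial alcohol. The radical must choose the C3 aldehyde over the C14 aldehyde and must add before it is reduced or disproportionates; the first is secured by ring size (six- against eight-membered closure), the second by the slow capture of a tertiary radical by the bulky titanium reagent and by high dilution.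

Step 9
Reactants: 11 (3R,4S,5S,8S,9R,10R)-3,8,18-trihydroxy-15,16-dinorlabdan-14-al
Product: 12 (3R,4S,5S,8S,9R,10R)-3,8,18-trihydroxy-15-norlabd-13(16)-en-14-al
Conditions: aq CH2O, pyrrolidine (20 mol %), EtCO2H (20 mol %), i-PrOH, 45 °C
Reagents that add atoms: formaldehyde, C=O
Why: The amine-catalysed Mannich condensation–elimination (α-methylenation of an aldehyde) should install C16 on C13 under nearly neutral conditions that the three free hydroxyl groups tolerate, and no stereocentre is formed.

Step 10
Reactants: 12 (3R,4S,5S,8S,9R,10R)-3,8,18-trihydroxy-15-norlabd-13(16)-en-14-al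
Product: 13 (3R,4S,5S,8S,9R,10R)-labda-13(16),14-diene-3,8,18-triol
Conditions: Ph3PCH3Br, KOtBu, THF, 0 °C; then 12, −78 to 0 °C
Reagents that add atoms: methyltriphenylphosphonium bromide, C[P+](c1ccccc1)(c1ccccc1)c1ccccc1.[Br-]
Why: Wittig methylenation of the 2-substituted acrolein should give the 2-substituted 1,3-butadiene, since the aldehyde reacts far faster than the ylide is quenched by the less acidic alcohols, and no stereocentre is touched.

Step 11
Reactants: 13 (3R,4S,5S,8S,9R,10R)-labda-13(16),14-diene-3,8,18-triol
Product: 15 (3R,4S,5S,8S,9R,10R)-8,18-dihydroxylabda-13(16),14-dien-3-yl acetate (target CNP0313672.1), via cyclic 3,18-orthoacetate 14 (not isolated)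
Conditions: MeC(OMe)3, CSA (5 mol %), CH2Cl2, rt; then 80% aq AcOH, 0 °C
Reagents that add atoms: trimethyl orthoacetate, COC(C)(OC)OC; water, O
Why: In this orthoester-mediated monoacylation of a diol the 3,18-diol forms a trans-fused cyclic orthoacetate whose kinetic acid hydrolysis should open towards the ester of the more hindered secondary oxygen and free the primary C18 hydroxyl, while the tertiary C8 hydroxyl cannot be held in a ring and stays free.

**Compound list**

1 | (1S,5S)-(−)-verbenone | CC1=CC(=O)[C@H]2C[C@@H]1C2(C)C | starting material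
2 | (1S,4R,5R)-4,6,6-trimethyl-4-vinylbicyclo[3.1.1]heptan-2-one | O=C1C[C@](C)(C=C)[C@@H]2C[C@H]1C2(C)C | intermediate
3 | C9 lithium enolate of 2 | [Li+].[O-]C1=C[C@](C)(C=C)[C@@H]2C[C@H]1C2(C)C | intermediate
4 | (1S,3R,4R,5R)-3-allyl-4,6,6-trimethyl-4-vinylbicyclo[3.1.1]heptan-2-one | C=CC[C@@H]1[C@](C)(C=C)[C@@H]2C[C@H](C1=O)C2(C)C | intermediate
5 | (4R,5R,6R)-6-allyl-5-methyl-4-(prop-1-en-2-yl)-5-vinylcyclohex-1-en-1-yl acetate | C=CC[C@@H]1[C@](C)(C=C)[C@H](CC=C1OC(C)=O)C(C)=C | intermediate
6 | ring B lithium enolate (C7=C8) from 5 | [Li+].C=CC[C@@H]1[C@](C)(C=C)[C@H](CC=C1[O-])C(C)=C | intermediate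
7 | (2R,3R,4R)-2-allyl-3-methyl-4-(prop-1-en-2-yl)-3-vinylcyclohexan-1-one | C=CC[C@@H]1[C@](C)(C=C)[C@H](CCC1=O)C(C)=C | intermediate
8 | (1S,2R,3R,4R)-2-allyl-1,3-dimethyl-4-(prop-1-en-2-yl)-3-vinylcyclohexan-1-ol | C=CC[C@@H]1[C@](C)(C=C)[C@H](CC[C@]1(C)O)C(C)=C | intermediate
9 | epoxide of 8 at the isopropenyl group (both oxirane epimers) | C=CC[C@@H]1[C@](C)(C=C)[C@H](CC[C@]1(C)O)C2(C)CO2 | intermediate
10 | epoxy dialdehyde (3-oxopropyl on C10, 4-oxobutyl on C9, 2-methyloxiran-2-yl on C5) | O=CCCC[C@@H]1[C@](C)(CCC=O)[C@H](CC[C@]1(C)O)C2(C)CO2 | intermediate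
11 | (3R,4S,5S,8S,9R,10R)-3,8,18-trihydroxy-15,16-dinorlabdan-14-al | O=CCCC[C@@H]1[C@]2(C)CC[C@@H](O)[C@](C)(CO)[C@H]2CC[C@]1(C)O | intermediate
12 | (3R,4S,5S,8S,9R,10R)-3,8,18-trihydroxy-15-norlabd-13(16)-en-14-al | O=CC(=C)CC[C@@H]1[C@]2(C)CC[C@@H](O)[C@](C)(CO)[C@H]2CC[C@]1(C)O | intermediate
13 | (3R,4S,5S,8S,9R,10R)-labda-13(16),14-diene-3,8,18-triol | C=CC(=C)CC[C@@H]1[C@]2(C)CC[C@@H](O)[C@](C)(CO)[C@H]2CC[C@]1(C)O | intermediate
14 | cyclic 3,18-orthoacetate (2-methoxy-2-methyl-1,3-dioxane) of 13 | C=CC(=C)CC[C@@H]1[C@]2(C)CC[C@H]3OC(C)(OC)OC[C@]3(C)[C@H]2CC[C@]1(C)O | intermediate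
15 | (3R,4S,5S,8S,9R,10R)-8,18-dihydroxylabda-13(16),14-dien-3-yl acetate | C=CC(=C)CC[C@@H]1[C@]2(C)CC[C@@H](OC(C)=O)[C@](C)(CO)[C@H]2CC[C@]1(C)O | target

Total step count: 11. Longest linear sequence: 11 steps from 1.

**Steps most likely to fail**

**Step 8.**
- What may go wrong: the tertiary radical may be reduced or may disproportionate before it adds. The addition to the aldehyde may revert by β-scission. The facial selectivity at C3 may be poor.
- Change of approach: the fallback changes the acceptor and moves the control of C3 to a separate hydride reduction.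
- Route: it sets out from 10.
  - I2 and aqueous NH3 in THF would convert both aldehydes into the epoxy dinitrile F1.
  - Cp2TiCl (from Cp2TiCl2 and Mn, THF, rt) would open the oxirane. The C4 radical would add 6-exo-dig to the C3 nitrile, an addition that does not revert because the iminyl radical is reduced at once. Hydrolytic work-up would give the 3-oxo-18-hydroxy nitrile F2.
  - NaBH4 in MeOH at 0 °C, as with 4,4-disubstituted 3-oxo terpenoids, would give the equatorial alcohol in the triol nitrile F3.
  - Excess i-Bu2AlH (CH2Cl2, −78 °C) and mild acid hydrolysis would turn the C14 nitrile into the aldehyde.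
- The route is rejoined at 11.

**Step 5.**
- What may go wrong: the methyl nucleophile may attack the other face of the flexible ketone, or C9 may epimerise by enolisation.

**Step 11.**
- What may go wrong: the orthoester may open towards the primary acetate, or the acetyl group may migrate from O3 to O18 during isolation.
- Change of approach: the fallback uses protecting groups instead.
- Route: it sets out from 13.
  - TBSCl and imidazole (DMF, 0 °C) would silylate only the primary alcohol to give the 18-silyl ether F4.
  - Ac2O, DMAP and pyridine (rt) would acetylate the secondary C3 hydroxyl but not the tertiary one, giving the 3-acetate 18-silyl ether F5.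
  - HF·pyridine in THF/pyridine (0 °C), an acidic desilylation that avoids base-induced acyl migration, would remove the silyl group.
- The route ends at 15.

Further compounds
F1 | step 8 | epoxy dinitrile (2-cyanoethyl on C10, 3-cyanopropyl on C9, 2-methyloxiran-2-yl on C5) | N#CCCC[C@@H]1[C@](C)(CCC#N)[C@H](CC[C@]1(C)O)C2(C)CO2
F2 | step 8 | (4S,5S,8S,9R,10R)-8,18-dihydroxy-3-oxo-15,16-dinorlabdane-14-nitrile | N#CCCC[C@@H]1[C@]2(C)CCC(=O)[C@](C)(CO)[C@H]2CC[C@]1(C)O
F3 | step 8 | (3R,4S,5S,8S,9R,10R)-3,8,18-trihydroxy-15,16-dinorlabdane-14-nitrile | N#CCCC[C@@H]1[C@]2(C)CC[C@@H](O)[C@](C)(CO)[C@H]2CC[C@]1(C)O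
F4 | step 11 | 18-O-tert-butyldimethylsilyl ether of 13 | C=CC(=C)CC[C@@H]1[C@]2(C)CC[C@@H](O)[C@](C)(CO[Si](C)(C)C(C)(C)C)[C@H]2CC[C@]1(C)O
F5 | step 11 | 3-acetate of F4 | C=CC(=C)CC[C@@H]1[C@]2(C)CC[C@@H](OC(C)=O)[C@](C)(CO[Si](C)(C)C(C)(C)C)[C@H]2CC[C@]1(C)O
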